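One X per G cannot be the whole count: in the north-west flask that count leaves 51.1% of the X free at 4.00 min, yet G crept from 50.0% at 2.50 min to 53.8% there.

all flasks: L 0.50 M
- north-west: X 0.55 M; the very flask that is asked about, followed so far
- south: X 0.83 M; run made earlier
- flask: X 0.550 M; time 8.0 min

| run | time / min | L / % | G / % |
|---|---|---|---|
| north-west | 0.200 | 89.1 | 4.4 |
| north-west | 0.667 | 72.9 | 18.4 |
| north-west | 1.00 | 60.7 | 27.3 |
| north-west | 1.50 | 48.0 | 36.8 |
| north-west | 2.50 | 30.4 | 50.0 |
| north-west | 3.00 | 25.9 | 51.5 |
| north-west | 4.00 | 19.9 | 53.8 |
| south | 0.333 | 82.6 | 12.3 |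
| south | 0.833 | 61.7 | 28.8 |
| south | 1.50 | 37.4 | 49.9 |
| south | 2.50 | 11.3 | 70.0 |
| south | 3.00 | 3.9 | 74.3 |
| south | 4.00 | 0.6 | 80.9 |
| south | 6.00 | 0.1 | 83.5 |

(each reading ± 0.5 percentage points)

- L is a solid; its amount is given per volume of the solution
- the numbers in the tables scatter with a standard deviation of 0.5 percentage points
- reactions considered so far: J + X -> D + G; X + D <-> E; J <-> Q; L <-> J
- at the start none of L is in solution
- what has only dissolved of L counts as not reacted
- what has gone from J into another species counts as reacted, even if it can come back
- the earlier runs do not show how much of X is bound; that part of a forecast is a guess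

- part of the L that has reacted (what has only dissolved counts as not reacted) at 8.0 min
- share of the unused X that is free and not bound as E, at 8.0 min

1. Each G comes with a D, and D takes up a further X as E, so with strong binding I counted two X per G.
2. I named the ceiling, half the X charge over the L charge, as G in percent of the L charged: 55.0% for the north-west flask.
3. The south run tests this: its ceiling is 83.0%, and G read 83.5% at 6.00 min.
4. For the north-west flask at 8.0 min I froze G at the ceiling. What L and G lack at 4.00 min is J plus Q, 26.3%, and I froze that too.
5. Reacted L is G plus Q, since dissolved L counts as unreacted. The readings do not split J from Q, so I gave Q a fraction 0.5 of that sum and committed to 68.1%. That split was my weak link.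
6. The forecast gave 66% for c and 3% for fr, saying “The J/Q split is not resolved by the data.” My number stood above its c.

The flask gives 72.0% for c and 0.583% for fr.

    J + X → D + G (k = 0.190 /M/s)
    X + D ⇌ E, settled at all times (K = 14000 /M)
    J ⇌ Q (K = 1.30, k = 0.0210 /s)
    L ⇌ J, rate k4*(cs4 - [J]) while solid is left; crystals form when [J] > cs4 (solubility = 0.0620 M, k = 0.100 /s)

At 8.0 min the north-west flask holds G 56.1% against the ceiling 55.0%, and Q 16.0% beside J 12.3%; the J and Q equilibrium constant 1.3 reforges my even split into 69.9%. In the north-west flask the half-life of X by J + X → D + G is then 0.99 min, short against 8.0 min, and free X, the limiting reagent, stands at 0.29% of its charge. With 1.4 M of X the neighbour flask has a ceiling of 140%, above the L charged. Two X for each L charged leave 28.6% of the X in that neighbour flask, and at G 99.9% it holds 29% unbound.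

The runs were computed from invented constants, and the scatter is random.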